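**Plan** (germacranolide numbering: C1 acetoxy, C4–C5 oxirane, C6 lactone O, C7=C11, C8 methacrylate, C10 methyl, C12 lactone C=O, C13 CH2OH)

- Retrosynthesis cuts, in order: the O8 and O1 acyl groups and an O13 PMB ether; the ten-membered ring at C7–C8 (alkenyl triflate + aldehyde); C1–C10 (crotylboration); the butenolide at C7–C11 and O6–C12; both oxirane C–O bonds; C6–C7 (alkenyl iodide + dimethyl oxalate).
- Forward: the C1–C7 chain is built first, the oxirane is closed, then the butenolide (as its C7 triflate); the chain is extended by C10–C9–C8 and the ten-membered carbocycle is closed last.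
- Enabling feature: in the target the trans C4–C5 oxirane lies next to the C6 lactone carbinol in a threo relationship, and in the parent E olefin the C4 methyl is cis to C6. A free C6 hydroxyl can therefore direct the epoxidation under A(1,3) control.
- Stereochemistry: C6 from Ru-catalysed asymmetric transfer hydrogenation; C4 and C5 relayed from C6 in the directed epoxidation; C1 and C10 from reagent-controlled (Z)-crotylboration; C8 from the ring-closing Ni/Cr addition under the bias of the existing centres.

Key step: step 5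

Assumption: 3-[(4-methoxybenzyl)oxy]propanoic acid (10) is taken as a purchasable building block, and the enantiomer of the Ru catalyst that delivers the drawn configuration is fixed in a first screen.

**Route**

Step 1
Reactants: 1 4-pentyn-1-ol
Product: 3 (E)-5-iodo-4-methylpent-4-en-1-ol, via alkenylalane 2 (not isolated)
Conditions: AlMe3, Cp2ZrCl2 (cat.), CH2Cl2, 0 °C → rt; then I2, THF, −30 → 0 °C
Reagents that add atoms: trimethylaluminium C[Al](C)C; iodine II
Why: Negishi zirconium-catalysed carboalumination adds methyl and aluminium syn across the terminal alkyne with aluminium at the terminus, and iodinolysis of the alkenyl–Al bond with retention should give the E iodide in which the C4 methyl is cis to the future C6.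

Step 2
Reactants: 3 (E)-5-iodo-4-methylpent-4-en-1-ol
Product: 4 tert-butyl{[(E)-5-iodo-4-methylpent-4-en-1-yl]oxy}dimethylsilane
Conditions: TBSCl, imidazole, CH2Cl2, rt
Reagents that add atoms: tert-butyldimethylsilyl chloride CC(C)(C)[Si](C)(C)Cl
Why: Imidazole-promoted silylation of the primary alcohol (TBS ether formation) masks the C1 hydroxyl for the organolithium step.

Step 3
Reactants: 4 tert-butyl{[(E)-5-iodo-4-methylpent-4-en-1-yl]oxy}dimethylsilane; 5 dimethyl oxalate
Product: 7 methyl (3E)-7-[(tert-butyldimethylsilyl)oxy]-4-methyl-2-oxohept-3-enoate, via alkenyllithium 6 (not isolated)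
Conditions: t-BuLi (2 equiv), Et2O, −78 °C; cannulated into 5 (3 equiv), THF, −78 °C; AcOH quench at −78 °C
Reagents that add atoms: none
Why: Lithium–iodine exchange proceeds with retention of olefin geometry, and acylation of the alkenyllithium by excess dimethyl oxalate under inverse addition (organolithium addition to a dialkyl oxalate) should stop at the α-keto ester because the tetrahedral adduct persists until the cold quench.

Step 4
Reactants: 7 methyl (3E)-7-[(tert-butyldimethylsilyl)oxy]-4-methyl-2-oxohept-3-enoate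
Product: 8 methyl (2R,3E)-7-[(tert-butyldimethylsilyl)oxy]-2-hydroxy-4-methylhept-3-enoate
Conditions: RuCl(TsDPEN)(p-cymene) (1 mol%; the antipode that gives the 2R product), HCO2H/Et3N (5:2), CH2Cl2, rt
Reagents that add atoms: none
Why: Noyori asymmetric transfer hydrogenation reduces the activated α-keto group chemoselectively beside the β,β-disubstituted olefin, and the alkenyl arm is expected to occupy the site usually taken by an aryl group (as in aryl glyoxylates), so hydride delivery from the chosen catalyst enantiomer should set the 2R carbinol, the future C6.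

Step 5
Reactants: 8 methyl (2R,3E)-7-[(tert-butyldimethylsilyl)oxy]-2-hydroxy-4-methylhept-3-enoate
Product: 9 methyl (2R)-2-[(2R,3R)-3-{3-[(tert-butyldimethylsilyl)oxy]propyl}-3-methyloxiran-2-yl]-2-hydroxyacetate
Conditions: mCPBA, CH2Cl2, 0 °C
Reagents that add atoms: 3-chloroperoxybenzoic acid O=C(OO)c1cccc(Cl)c1
Why: The peracid is hydrogen-bonded by the C6 hydroxyl and transfers its distal oxygen to the C4=C5 π-bond in a concerted suprafacial (butterfly) step, the closest known reaction being the Henbest hydroxyl-directed epoxidation of secondary allylic alcohols. The oxirane is closed in this single [2+1] oxygen-atom transfer with both C–O bonds forming together, so the E geometry is carried over as the trans arrangement of C6 on C5 and C3 on C4. The reactive rotamer holds the C6–H bond in the olefin plane, because OH or CO2Me in that position would clash with the cis C4 methyl (A(1,3) strain), and OH and CO2Me then flank the two π-faces. Oxygen is delivered to the face syn to OH, which is also the face not screened by the larger CO2Me, so C5 (R) and C4 (R) are both set from C6 (R) as the threo epoxy alcohol. The step needs threo over erythro selectivity, which the cis C4 methyl of the E trisubstituted olefin secures, and the electron-rich trisubstituted alkene should remain reactive toward the peracid despite the neighbouring ester.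

Step 6
Reactants: 9 methyl (2R)-2-[(2R,3R)-3-{3-[(tert-butyldimethylsilyl)oxy]propyl}-3-methyloxiran-2-yl]-2-hydroxyacetate; 10 3-[(4-methoxybenzyl)oxy]propanoic acid
Product: 11 methyl (2R)-2-[(2R,3R)-3-{3-[(tert-butyldimethylsilyl)oxy]propyl}-3-methyloxiran-2-yl]-2-({3-[(4-methoxybenzyl)oxy]propanoyl}oxy)acetate
Conditions: EDC·HCl, DMAP (cat.), CH2Cl2, 0 °C → rt
Reagents that add atoms: none
Why: Steglich esterification (carbodiimide activation with DMAP acyl transfer) acylates the secondary C6 hydroxyl under near-neutral conditions that leave the oxirane and methyl ester alone, bringing in C12, C11 and the protected C13 in one piece.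

Step 7
Reactants: 11 methyl (2R)-2-[(2R,3R)-3-{3-[(tert-butyldimethylsilyl)oxy]propyl}-3-methyloxiran-2-yl]-2-({3-[(4-methoxybenzyl)oxy]propanoyl}oxy)acetate
Product: 13 (2R)-2-[(2R,3R)-3-{3-[(tert-butyldimethylsilyl)oxy]propyl}-3-methyloxiran-2-yl]-4-{[(4-methoxybenzyl)oxy]methyl}-5-oxo-2,5-dihydrofuran-3-yl trifluoromethanesulfonate, via lithium tetronate 12 (not isolated)
Conditions: LiHMDS (2.2 equiv), THF, −78 °C; then Comins' reagent, −78 → 0 °C
Reagents that add atoms: N-(5-chloropyridin-2-yl)bis(trifluoromethanesulfonimide) FC(F)(F)S(=O)(=O)N(c1ccc(Cl)cn1)S(=O)(=O)C(F)(F)F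
Why: Kinetic deprotonation of the less hindered acyl CH2 by LiHMDS and 5-exo-trig attack of the ester enolate on the C7 methyl ester (Dieckmann cyclisation of an α-acyloxy ester to a tetronate) should form the C7–C11 bond faster than loss of the β-alkoxide at −78 °C, the tetronate anion being no longer acidic at C6, and O-sulfonylation of that anion gives the C7 alkenyl triflate without isolation of the free tetronic acid.

Step 8
Reactants: 13 the TBS-protected triflate
Product: 14 (2R)-2-[(2R,3R)-3-(3-hydroxypropyl)-3-methyloxiran-2-yl]-4-{[(4-methoxybenzyl)oxy]methyl}-5-oxo-2,5-dihydrofuran-3-yl trifluoromethanesulfonate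
Conditions: Et3N·3HF, MeCN/THF, rt
Reagents that add atoms: none
Why: Fluoride-mediated desilylation with the weakly acidic, non-basic amine–HF complex removes the primary TBS ether while the base-labile triflate, the acid-labile oxirane and the PMB ether persist.

Step 9
Reactants: 14 the primary alcohol
Product: 15 (2R)-4-{[(4-methoxybenzyl)oxy]methyl}-2-[(2R,3R)-3-methyl-3-(3-oxopropyl)oxiran-2-yl]-5-oxo-2,5-dihydrofuran-3-yl trifluoromethanesulfonate
Conditions: Dess–Martin periodinane, pyridine, CH2Cl2, 0 °C → rt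
Reagents that add atoms: none
Why: Dess–Martin oxidation converts the primary alcohol to the C1 aldehyde under mild buffered conditions without over-oxidation.

Step 10
Reactants: 15 the C1 aldehyde
Product: 17 (2R)-2-{(2R,3R)-3-[(3S,4S)-3-hydroxy-4-methylhex-5-en-1-yl]-3-methyloxiran-2-yl}-4-{[(4-methoxybenzyl)oxy]methyl}-5-oxo-2,5-dihydrofuran-3-yl trifluoromethanesulfonate, via diisopinocampheylborinate 16 (not isolated)
Conditions: cis-2-butene, t-BuOK, n-BuLi, THF, −78 → −45 °C; (+)-Ipc2BOMe [from (−)-α-pinene], −78 °C; BF3·OEt2; then 15, −78 °C; NaBO3·4H2O, THF/H2O, rt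
Reagents that add atoms: cis-2-butene C/C=C\C
Why: Brown asymmetric crotylboration passes through a closed chair (Zimmerman–Traxler) transition state, so the Z reagent should give the syn C1–OH/C10–CH3 pair, and the isopinocampheyl groups derived from (−)-α-pinene direct attack to the Re face of the aldehyde, setting 1S,10S independently of the remote C4–C6 centres while the non-basic borane leaves the triflate and oxirane untouched.

Step 11
Reactants: 17 the homoallylic alcohol
Product: 18 (2R)-2-{(2R,3R)-3-[(3S,4S)-3-acetoxy-4-methylhex-5-en-1-yl]-3-methyloxiran-2-yl}-4-{[(4-methoxybenzyl)oxy]methyl}-5-oxo-2,5-dihydrofuran-3-yl trifluoromethanesulfonate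
Conditions: Ac2O, pyridine, CH2Cl2, rt
Reagents that add atoms: acetic anhydride CC(=O)OC(C)=O
Why: Pyridine-mediated acetylation of the secondary C1 alcohol installs the acetate of the target at once, so no further protecting group is needed at this position.

Step 12
Reactants: 18 the acetate
Product: 20 (2R)-2-{(2R,3R)-3-[(3S,4S)-3-acetoxy-6-hydroxy-4-methylhexyl]-3-methyloxiran-2-yl}-4-{[(4-methoxybenzyl)oxy]methyl}-5-oxo-2,5-dihydrofuran-3-yl trifluoromethanesulfonate, via B-alkyl-9-BBN adduct 19 (not isolated)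
Conditions: 9-BBN, THF, 0 °C → rt; then NaBO3·4H2O, THF/H2O, 0 °C → rt
Reagents that add atoms: sodium perborate [Na+].[O-]B1OO1
Why: 9-BBN adds to the terminal carbon of the monosubstituted alkene (anti-Markovnikov hydroboration) and ignores the electron-poor tetrasubstituted butenolide olefin, and mild perborate oxidation of the C–B bond should give the primary C8 alcohol without disturbing the acetate or triflate.

Step 13
Reactants: 20 the C8 primary alcohol
Product: 21 (2R)-2-{(2R,3R)-3-[(3S,4S)-3-acetoxy-4-methyl-6-oxohexyl]-3-methyloxiran-2-yl}-4-{[(4-methoxybenzyl)oxy]methyl}-5-oxo-2,5-dihydrofuran-3-yl trifluoromethanesulfonate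
Conditions: Dess–Martin periodinane, pyridine, CH2Cl2, 0 °C → rt
Reagents that add atoms: none
Why: Dess–Martin oxidation gives the C8 aldehyde needed for ring closure, the acetate, triflate and oxirane being inert to the periodinane.

Step 14
Reactants: 21 the triflate aldehyde
Product: 22 (1S,4R,5R,6S,8S,10S)-1-acetoxy-4,5-epoxy-8-hydroxy-13-[(4-methoxybenzyl)oxy]germacr-7(11)-en-12,6-olide
Conditions: CrCl2 (10 equiv), NiCl2 (10 mol%), degassed DMF/THF, rt, 2 mM, slow addition
Reagents that add atoms: none
Why: Ni(0) inserts into the alkenyl C–OTf bond and transmetalation gives an alkenylchromium(III) species that adds to the C8 aldehyde (Nozaki–Hiyama–Kishi reaction, established for alkenyl triflates and for medium-ring closure), forming C7–C8 and the ten-membered ring under high dilution, with C8 set by the ring-closing conformation, expected to place the aldehyde hydrogen in the butenolide plane next to C13 and bring C9 in from the face opposite C5, which corresponds to 8S.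

Step 15
Reactants: 22 the macrocyclic C8 alcohol
Product: 23 (1S,4R,5R,6S,8S,10S)-1-acetoxy-4,5-epoxy-13-[(4-methoxybenzyl)oxy]-8-(methacryloyloxy)germacr-7(11)-en-12,6-olide
Conditions: methacrylic anhydride, Et3N, DMAP (cat.), CH2Cl2, 0 °C → rt
Reagents that add atoms: methacrylic anhydride C=C(C)C(=O)OC(=O)C(C)=C
Why: DMAP-catalysed acylation with the anhydride esterifies the secondary C8 alcohol with retention, the mild amine base not being strong enough to remove the γ-proton at C6.

Step 16
Reactants: 23 the PMB-protected methacrylate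
Product: 24 glaucolide L
Conditions: DDQ, CH2Cl2/pH 7 phosphate buffer, 0 °C → rt
Reagents that add atoms: none
Why: DDQ oxidises the electron-rich p-methoxybenzyl ether through a charge-transfer complex to an oxocarbenium ion that water hydrolyses (oxidative PMB cleavage), leaving the methacrylate, acetate, oxirane and butenolide unchanged and releasing the C13 primary alcohol of the target.

**Compound list**

1 | 4-pentyn-1-ol | C#CCCCO | starting material
2 | dimethyl[(1E)-5-[(dimethylalumanyl)oxy]-2-methylpent-1-en-1-yl]alumane (alkenylalane) | C[Al](C)/C=C(C)/CCCO[Al](C)C | intermediate (not isolated)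
3 | (E)-5-iodo-4-methylpent-4-en-1-ol | OCCC/C(C)=C/I | intermediate
4 | tert-butyl{[(E)-5-iodo-4-methylpent-4-en-1-yl]oxy}dimethylsilane | CC(C)(C)[Si](C)(C)OCCC/C(C)=C/I | intermediate
5 | dimethyl oxalate | COC(=O)C(=O)OC | starting material
6 | [(1E)-5-[(tert-butyldimethylsilyl)oxy]-2-methylpent-1-en-1-yl]lithium (alkenyllithium) | [Li]/C=C(C)/CCCO[Si](C)(C)C(C)(C)C | intermediate (not isolated)
7 | methyl (3E)-7-[(tert-butyldimethylsilyl)oxy]-4-methyl-2-oxohept-3-enoate | COC(=O)C(=O)/C=C(C)/CCCO[Si](C)(C)C(C)(C)C | intermediate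
8 | methyl (2R,3E)-7-[(tert-butyldimethylsilyl)oxy]-2-hydroxy-4-methylhept-3-enoate | COC(=O)[C@H](O)/C=C(C)/CCCO[Si](C)(C)C(C)(C)C | intermediate
9 | methyl (2R)-2-[(2R,3R)-3-{3-[(tert-butyldimethylsilyl)oxy]propyl}-3-methyloxiran-2-yl]-2-hydroxyacetate | COC(=O)[C@H](O)[C@H]1O[C@]1(C)CCCO[Si](C)(C)C(C)(C)C | intermediate
10 | 3-[(4-methoxybenzyl)oxy]propanoic acid | OC(=O)CCOCc1ccc(OC)cc1 | starting material
11 | methyl (2R)-2-[(2R,3R)-3-{3-[(tert-butyldimethylsilyl)oxy]propyl}-3-methyloxiran-2-yl]-2-({3-[(4-methoxybenzyl)oxy]propanoyl}oxy)acetate | COC(=O)[C@H](OC(=O)CCOCc1ccc(OC)cc1)[C@H]1O[C@]1(C)CCCO[Si](C)(C)C(C)(C)C | intermediate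
12 | lithium (2R)-2-[(2R,3R)-3-{3-[(tert-butyldimethylsilyl)oxy]propyl}-3-methyloxiran-2-yl]-4-{[(4-methoxybenzyl)oxy]methyl}-5-oxo-2,5-dihydrofuran-3-olate (lithium tetronate) | O=C1O[C@H]([C@H]2O[C@]2(C)CCCO[Si](C)(C)C(C)(C)C)C([O-])=C1COCc1ccc(OC)cc1.[Li+] | intermediate (not isolated)
13 | (2R)-2-[(2R,3R)-3-{3-[(tert-butyldimethylsilyl)oxy]propyl}-3-methyloxiran-2-yl]-4-{[(4-methoxybenzyl)oxy]methyl}-5-oxo-2,5-dihydrofuran-3-yl trifluoromethanesulfonate | O=C1O[C@H]([C@H]2O[C@]2(C)CCCO[Si](C)(C)C(C)(C)C)C(OS(=O)(=O)C(F)(F)F)=C1COCc1ccc(OC)cc1 | intermediate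
14 | (2R)-2-[(2R,3R)-3-(3-hydroxypropyl)-3-methyloxiran-2-yl]-4-{[(4-methoxybenzyl)oxy]methyl}-5-oxo-2,5-dihydrofuran-3-yl trifluoromethanesulfonate | O=C1O[C@H]([C@H]2O[C@]2(C)CCCO)C(OS(=O)(=O)C(F)(F)F)=C1COCc1ccc(OC)cc1 | intermediate
15 | (2R)-4-{[(4-methoxybenzyl)oxy]methyl}-2-[(2R,3R)-3-methyl-3-(3-oxopropyl)oxiran-2-yl]-5-oxo-2,5-dihydrofuran-3-yl trifluoromethanesulfonate | O=C1O[C@H]([C@H]2O[C@]2(C)CCC=O)C(OS(=O)(=O)C(F)(F)F)=C1COCc1ccc(OC)cc1 | intermediate
16 | O-[bis(isopinocampheyl)boryl] derivative of 17 (diisopinocampheylborinate) | O=C1O[C@H]([C@H]2O[C@]2(C)CC[C@H](OB([C@H]3C[C@H]4C[C@@H]([C@@H]3C)C4(C)C)[C@H]3C[C@H]4C[C@@H]([C@@H]3C)C4(C)C)[C@@H](C)C=C)C(OS(=O)(=O)C(F)(F)F)=C1COCc1ccc(OC)cc1 | intermediate (not isolated)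
17 | (2R)-2-{(2R,3R)-3-[(3S,4S)-3-hydroxy-4-methylhex-5-en-1-yl]-3-methyloxiran-2-yl}-4-{[(4-methoxybenzyl)oxy]methyl}-5-oxo-2,5-dihydrofuran-3-yl trifluoromethanesulfonate | O=C1O[C@H]([C@H]2O[C@]2(C)CC[C@H](O)[C@@H](C)C=C)C(OS(=O)(=O)C(F)(F)F)=C1COCc1ccc(OC)cc1 | intermediate
18 | (2R)-2-{(2R,3R)-3-[(3S,4S)-3-acetoxy-4-methylhex-5-en-1-yl]-3-methyloxiran-2-yl}-4-{[(4-methoxybenzyl)oxy]methyl}-5-oxo-2,5-dihydrofuran-3-yl trifluoromethanesulfonate | O=C1O[C@H]([C@H]2O[C@]2(C)CC[C@H](OC(C)=O)[C@@H](C)C=C)C(OS(=O)(=O)C(F)(F)F)=C1COCc1ccc(OC)cc1 | intermediate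
19 | B-alkyl-9-borabicyclo[3.3.1]nonane adduct of 18 (boron on C8) | O=C1O[C@H]([C@H]2O[C@]2(C)CC[C@H](OC(C)=O)[C@@H](C)CCB3C4CCCC3CCC4)C(OS(=O)(=O)C(F)(F)F)=C1COCc1ccc(OC)cc1 | intermediate (not isolated)
20 | (2R)-2-{(2R,3R)-3-[(3S,4S)-3-acetoxy-6-hydroxy-4-methylhexyl]-3-methyloxiran-2-yl}-4-{[(4-methoxybenzyl)oxy]methyl}-5-oxo-2,5-dihydrofuran-3-yl trifluoromethanesulfonate | O=C1O[C@H]([C@H]2O[C@]2(C)CC[C@H](OC(C)=O)[C@@H](C)CCO)C(OS(=O)(=O)C(F)(F)F)=C1COCc1ccc(OC)cc1 | intermediate
21 | (2R)-2-{(2R,3R)-3-[(3S,4S)-3-acetoxy-4-methyl-6-oxohexyl]-3-methyloxiran-2-yl}-4-{[(4-methoxybenzyl)oxy]methyl}-5-oxo-2,5-dihydrofuran-3-yl trifluoromethanesulfonate | O=C1O[C@H]([C@H]2O[C@]2(C)CC[C@H](OC(C)=O)[C@@H](C)CC=O)C(OS(=O)(=O)C(F)(F)F)=C1COCc1ccc(OC)cc1 | intermediate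
22 | (1S,4R,5R,6S,8S,10S)-1-acetoxy-4,5-epoxy-8-hydroxy-13-[(4-methoxybenzyl)oxy]germacr-7(11)-en-12,6-olide | O[C@H]1C[C@H](C)[C@@H](OC(C)=O)CC[C@@]2(C)O[C@@H]2[C@H]2OC(=O)C(COCc3ccc(OC)cc3)=C12 | intermediate
23 | (1S,4R,5R,6S,8S,10S)-1-acetoxy-4,5-epoxy-13-[(4-methoxybenzyl)oxy]-8-(methacryloyloxy)germacr-7(11)-en-12,6-olide | C=C(C)C(=O)O[C@H]1C[C@H](C)[C@@H](OC(C)=O)CC[C@@]2(C)O[C@@H]2[C@H]2OC(=O)C(COCc3ccc(OC)cc3)=C12 | intermediate
24 | glaucolide L, (1S,4R,5R,6S,8S,10S)-1-acetoxy-4,5-epoxy-13-hydroxy-8-(methacryloyloxy)germacr-7(11)-en-12,6-olide | C=C(C)C(=O)O[C@H]1C[C@H](C)[C@@H](OC(C)=O)CC[C@@]2(C)O[C@@H]2[C@H]2OC(=O)C(CO)=C12 | target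

**Count**

Total steps: 16. Longest linear sequence: 16 steps (1 to 24); 5 and 10 enter as purchased compounds.

**Steps most likely to fail**

1. Step 14 (Ni/Cr ring closure). The C8 configuration rests on conformational bias alone, so the aldehyde may be attacked on the other face or with poor facial discrimination. The fallback sets out from 21 and runs the same closure. The 8R carbinol, (1S,4R,5R,6S,8R,10S)-1-acetoxy-4,5-epoxy-8-hydroxy-13-[(4-methoxybenzyl)oxy]germacr-7(11)-en-12,6-olide F1, is then esterified with methacrylic acid under Mitsunobu conditions (PPh3, DIAD, toluene, 0 °C → rt). This SN2 displacement inverts C8 and comes back to the route at 23. Any 22 formed alongside goes through step 15, so both epimers converge on 23.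

2. Step 7 (Dieckmann closure and triflation). The β-alkoxy ester enolate may lose 4-methoxybenzyl oxide (E1cB) before it cyclises, or the amide base may deprotonate C6 and open the oxirane by β-elimination. The fallback sets out from 9, which is acylated with acryloyl chloride (i-Pr2NEt, CH2Cl2, −78 °C) to methyl (2R)-2-(acryloyloxy)-2-[(2R,3R)-3-{3-[(tert-butyldimethylsilyl)oxy]propyl}-3-methyloxiran-2-yl]acetate F2. Lithium 4-methoxybenzyl oxide (THF, −78 → −20 °C) then adds to the acrylate in an oxa-Michael step. The enolate formed this way closes onto the methyl ester (Michael-initiated Dieckmann), with no amide base present and with the alkoxide loss made reversible. This returns to the route at lithium tetronate 12, which is triflated as before to 13.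

3. Step 12 (hydroboration–oxidation). During the basic perborate oxidation of the alkylborane the alkenyl triflate may hydrolyse, or the oxirane may open from C6. The fallback sets out from 18 and oxidises the terminal alkene directly to the aldehyde by an aldehyde-selective (anti-Markovnikov) Wacker oxidation [PdCl2(PhCN)2, CuCl2, AgNO2, t-BuOH/MeNO2, O2, rt], with the homoallylic acetate supporting aldehyde selectivity. It comes back to the route at 21 without borane or basic peroxide, and no new compound lies on this path (F0).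

**Further compounds**

F1 | step 14 | (1S,4R,5R,6S,8R,10S)-1-acetoxy-4,5-epoxy-8-hydroxy-13-[(4-methoxybenzyl)oxy]germacr-7(11)-en-12,6-olide | O[C@@H]1C[C@H](C)[C@@H](OC(C)=O)CC[C@@]2(C)O[C@@H]2[C@H]2OC(=O)C(COCc3ccc(OC)cc3)=C12
F2 | step 7 | methyl (2R)-2-(acryloyloxy)-2-[(2R,3R)-3-{3-[(tert-butyldimethylsilyl)oxy]propyl}-3-methyloxiran-2-yl]acetate | COC(=O)[C@H](OC(=O)C=C)[C@H]1O[C@]1(C)CCCO[Si](C)(C)C(C)(C)C
F0 | step 12 | none | none
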